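**Plan**

1. Enabling feature: C4 of the cis-decalin carries CH3, C3, C5 and O3', and O3' sits on ring C next to the free 2'-OH. Ring C is a catechol monoether, so it can enter as its o-quinone, with C4 as the carbon of a ketene-derived enolate.
2. Cuts: the allyl groups go back to aryl bromides and the C3 methylene to a ketone. Ring A is cut at C1–C10 (radical closure onto a vinyl ketone) and C2–C3 (vinyl addition to an amide). The benzodioxinone behind that amide is cut at C4–O3' and C3–O2' into a ring B ketene and a ring C o-quinone.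
3. The ring B acid is cut at C4–C5 (Ireland–Claisen) back to (S)-carvone and propanoic acid. The quinone comes from 4-bromo-2,6-difluorobenzaldehyde and 4-bromophenol.
4. Forward: ring B comes from carvone and ring C is made as the quinone. The [4+2] joins them and closes a temporary lactone ring; the lactone is opened and ring A closes last. C3 deoxygenation, allylation and desilylation follow.
5. Stereochemistry: C7 from (S)-carvone; C5 by suprafacial [3,3] transfer from the trans allylic ester (Luche reduction, Mitsunobu inversion); C4 by the alkaloid catalyst in the key step; C10 by cis closure of ring A.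

Key step: step 11

Locants: eudesmane numbering for the terpenoid part (ring A = C1–C5, C10; ring B = C5–C10; C11 = carbinol carbon on C7; carvone C3, C2 and C5 become C5, C10 and C7). Ring C = C1'–C6', with O1' the aryloxy oxygen, O2' the free phenol, O3' the ether oxygen to C4, and C5' the allyl-bearing carbon. The target is (4R,5S,7R,10R): 4β-CH3, 4α-OAr, 5β-H, 7β-side chain, 10β-CH3.

The alkaloid pseudo-enantiomer whose facial preference gives the required C4 configuration in step 11 is chosen by trial.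

**Route**

Step 1
Reactants: 1 (S)-(+)-carvone
Product: 2 (5S)-5-(2-hydroxypropan-2-yl)-2-methylcyclohex-2-en-1-one
Conditions: 50% aq. H2SO4, 0 °C
Reagents that add atoms: water, O
Why: Acid-catalysed Markovnikov hydration of the isopropenyl group through its tertiary cation should give the tertiary alcohol, the electron-poor conjugated ring alkene being much less basic and the C5 centre of carvone not being enolisable.

Step 2
Reactants: 2 (5S)-5-(2-hydroxypropan-2-yl)-2-methylcyclohex-2-en-1-one
Product: 3 (5S)-2-methyl-5-{2-[(triethylsilyl)oxy]propan-2-yl}cyclohex-2-en-1-one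
Conditions: Et3SiOTf, 2,6-lutidine, CH2Cl2, −78 °C
Reagents that add atoms: triethylsilyl trifluoromethanesulfonate, CC[Si](CC)(CC)OS(=O)(=O)C(F)(F)F
Why: Silyl ether formation at a tertiary alcohol needs the silyl triflate, and 2,6-lutidine at low temperature is too weak a base to turn the enone into a silyl dienol ether.

Step 3
Reactants: 3 (5S)-2-methyl-5-{2-[(triethylsilyl)oxy]propan-2-yl}cyclohex-2-en-1-one
Product: 4 (1S,5S)-2-methyl-5-{2-[(triethylsilyl)oxy]propan-2-yl}cyclohex-2-en-1-ol (cis)
Conditions: NaBH4, CeCl3·7H2O, MeOH, −20 °C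
Reagents that add atoms: none
Why: Luche reduction delivers hydride 1,2 and axially to the half-chair that holds the large C5 substituent equatorial, which should give the cis allylic alcohol as it does with carvone itself.

Step 4
Reactants: 4 (1S,5S)-2-methyl-5-{2-[(triethylsilyl)oxy]propan-2-yl}cyclohex-2-en-1-ol; 5 propanoic acid
Product: 6 (1R,5S)-2-methyl-5-{2-[(triethylsilyl)oxy]propan-2-yl}cyclohex-2-en-1-yl propanoate (trans)
Conditions: PPh3, iPrO2CN=NCO2iPr, THF, 0 → 23 °C
Reagents that add atoms: none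
Why: Mitsunobu esterification proceeds by SN2 inversion at the secondary allylic carbinol carbon and should give the trans ester, whose C–O bond is pseudoaxial and therefore aligned for the coming [3,3] shift.

Step 5
Reactants: 6 (1R,5S)-2-methyl-5-{2-[(triethylsilyl)oxy]propan-2-yl}cyclohex-2-en-1-yl propanoate
Product: 9 2-[(1R,5R)-2-methyl-5-{2-[(triethylsilyl)oxy]propan-2-yl}cyclohex-2-en-1-yl]propanoic acid as a mixture of C4 epimers, via silyl ketene acetal 7 (not isolated), via trimethylsilyl ester 8 (not isolated)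
Conditions: LiN(iPr)2, THF, −78 °C; Me3SiCl, −78 → 60 °C; then H2O, citric acid work-up
Reagents that add atoms: none
Why: Ireland–Claisen rearrangement is suprafacial, so the new C4–C5 bond should form on the face the ester oxygen leaves, trans to the C7 substituent, which sets C5; the C4 methine forms as a mixture that step 11 erases.

Step 6
Reactants: 9 2-[(1R,5R)-2-methyl-5-{2-[(triethylsilyl)oxy]propan-2-yl}cyclohex-2-en-1-yl]propanoic acid
Product: 10 2-[(1R,5R)-2-methyl-5-{2-[(triethylsilyl)oxy]propan-2-yl}cyclohex-2-en-1-yl]propanoyl chloride (C4 epimers)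
Conditions: 1-chloro-N,N,2-trimethylprop-1-en-1-amine, CH2Cl2, 0 → 23 °C; used crude
Reagents that add atoms: 1-chloro-N,N,2-trimethylprop-1-en-1-amine, CC(C)=C(Cl)N(C)C
Why: Acid chloride formation with the neutral α-chloroenamine liberates no HCl, so the tertiary silyl ether and the ring alkene should survive.

Step 7
Reactants: 11 4-bromo-2,6-difluorobenzaldehyde; 12 4-bromophenol
Product: 13 4-bromo-2-(4-bromophenoxy)-6-fluorobenzaldehyde
Conditions: K2CO3, DMF, 23 °C (one equivalent of 12)
Reagents that add atoms: none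
Why: Nucleophilic aromatic substitution (addition–elimination) at a fluorine ortho to the formyl group should stop after one exchange because the aryloxy group introduced makes the ring less electrophilic.

Step 8
Reactants: 13 4-bromo-2-(4-bromophenoxy)-6-fluorobenzaldehyde
Product: 14 4-bromo-2-(4-bromophenoxy)-6-hydroxybenzaldehyde
Conditions: KOH, DMSO–H2O, 60 °C; then 1 M HCl
Reagents that add atoms: potassium hydroxide, [K+].[OH-]
Why: A second nucleophilic aromatic substitution by hydroxide at the remaining ortho fluorine should be selective, fluoride being a far better leaving group in this mechanism than bromide or aryloxide.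

Step 9
Reactants: 14 4-bromo-2-(4-bromophenoxy)-6-hydroxybenzaldehyde
Product: 16 5-bromo-3-(4-bromophenoxy)benzene-1,2-diol, via aryl formate 15 (not isolated)
Conditions: 30% H2O2, NaOH, H2O–THF, 0 → 23 °C, N2; then HCl
Reagents that add atoms: hydrogen peroxide, OO
Why: Dakin oxidation should apply, as hydroperoxide adds to the aldehyde, the aryl group carrying an ortho phenoxide migrates to oxygen and the formate is saponified in the same flask.

Step 10
Reactants: 16 5-bromo-3-(4-bromophenoxy)benzene-1,2-diol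
Product: 17 5-bromo-3-(4-bromophenoxy)cyclohexa-3,5-diene-1,2-dione
Conditions: Ag2O, MgSO4, Et2O, 0 °C, dark; filtered and used at once
Reagents that add atoms: none
Why: Dehydrogenation of a catechol to its o-quinone with Ag2O is neutral and anhydrous, which suits a quinone that would not tolerate nucleophiles or storage.

Step 11
Reactants: 10 2-[(1R,5R)-2-methyl-5-{2-[(triethylsilyl)oxy]propan-2-yl}cyclohex-2-en-1-yl]propanoyl chloride; 17 5-bromo-3-(4-bromophenoxy)cyclohexa-3,5-diene-1,2-dione
Product: 19 (3S)-6-bromo-8-(4-bromophenoxy)-3-methyl-3-[(1S,5R)-2-methyl-5-{2-[(triethylsilyl)oxy]propan-2-yl}cyclohex-2-en-1-yl]-2,3-dihydro-1,4-benzodioxin-2-one, via methyl(alkyl)ketene 18 (not isolated)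
Conditions: Et3N (1.05 equiv), THF, 23 °C (ketene formation); then O-benzoylquinidine or O-benzoylquinine (10 mol %, the pseudo-enantiomer selected for the 3S lactone 19), 17 in THF, −78 → −20 °C
Reagents that add atoms: none
Why: Proposed new method: Et3N dehydrochlorinates 10 to the methyl(alkyl)ketene 18, the quinuclidine nitrogen of the alkaloid adds to the ketene carbon C3 from the side of the small methyl group to give one geometry of a fully substituted ammonium enolate, its carbon C4 attacks quinone oxygen O3' with aromatisation of ring C, and the O2' phenoxide thus freed acylates at C3 and releases the catalyst. The closest known reaction types are the cinchona-alkaloid-catalysed [4+2] of monosubstituted ketene enolates with tetrahalo-o-quinones and the uncatalysed [4+2] of disubstituted ketenes with o-quinones; a dialkylketene, a quaternary carbon as the nucleophile and an unsymmetrical non-perhalogenated quinone go beyond both. The one ring formed, the 1,4-benzodioxin-2-one, closes in the second bond-forming event by 6-exo-trig attack of O2' on the acylammonium carbon. The one new stereocentre, C4, is set by the enolate face that the bound alkaloid leaves open, acting with or against the adjacent C5 centre, so both pseudo-enantiomeric catalysts are available to find the matched pair and the C4 epimer mixture in 10 is of no consequence. The step needs C4 to bond to O3' and not O2': O2' is flanked by the 4-bromophenoxy group at C1' while O3' has only H-4' beside it, and because the aryloxy group sits where the quinone LUMO has a small coefficient the bias is steric, sending the bulky quaternary carbon to the open oxygen and the flat acyl group to the crowded one. Pre-forming the ketene keeps free amine base away from the quinone and makes enolate formation independent of a slow deprotonation of a hindered acylammonium ion.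

Step 12
Reactants: 19 (3S)-6-bromo-8-(4-bromophenoxy)-3-methyl-3-[(1S,5R)-2-methyl-5-{2-[(triethylsilyl)oxy]propan-2-yl}cyclohex-2-en-1-yl]-2,3-dihydro-1,4-benzodioxin-2-one
Product: 20 (2S)-2-[5-bromo-3-(4-bromophenoxy)-2-hydroxyphenoxy]-N-methoxy-N-methyl-2-[(1S,5R)-2-methyl-5-{2-[(triethylsilyl)oxy]propan-2-yl}cyclohex-2-en-1-yl]propanamide
Conditions: MeNHOMe·HCl, iPrMgCl, THF, −20 → 0 °C
Reagents that add atoms: N,O-dimethylhydroxylamine hydrochloride, CNOC.Cl
Why: Aminolysis of the aryl ester, a good acylating agent, by the magnesium amide should open the lactone to the N-methoxy-N-methylamide and free the O2' phenol, and C4 carries no hydrogen so it cannot epimerise.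

Step 13
Reactants: 20 (2S)-2-[5-bromo-3-(4-bromophenoxy)-2-hydroxyphenoxy]-N-methoxy-N-methyl-2-[(1S,5R)-2-methyl-5-{2-[(triethylsilyl)oxy]propan-2-yl}cyclohex-2-en-1-yl]propanamide
Product: 21 (2S)-2-[5-bromo-3-(4-bromophenoxy)-2-{[tert-butyl(dimethyl)silyl]oxy}phenoxy]-N-methoxy-N-methyl-2-[(1S,5R)-2-methyl-5-{2-[(triethylsilyl)oxy]propan-2-yl}cyclohex-2-en-1-yl]propanamide
Conditions: tBuMe2SiOTf, 2,6-lutidine, CH2Cl2, 0 °C
Reagents that add atoms: tert-butyldimethylsilyl trifluoromethanesulfonate, CC(C)(C)[Si](C)(C)OS(=O)(=O)C(F)(F)F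
Why: Silyl ether formation with the triflate should reach the doubly flanked phenol, and the protection keeps O2' from closing a six-membered hemiketal onto the C3 ketone made next.

Step 14
Reactants: 21 (2S)-2-[5-bromo-3-(4-bromophenoxy)-2-{[tert-butyl(dimethyl)silyl]oxy}phenoxy]-N-methoxy-N-methyl-2-[(1S,5R)-2-methyl-5-{2-[(triethylsilyl)oxy]propan-2-yl}cyclohex-2-en-1-yl]propanamide
Product: 22 (4S)-4-[5-bromo-3-(4-bromophenoxy)-2-{[tert-butyl(dimethyl)silyl]oxy}phenoxy]-4-[(1S,5R)-2-methyl-5-{2-[(triethylsilyl)oxy]propan-2-yl}cyclohex-2-en-1-yl]pent-1-en-3-one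
Conditions: CH2=CHMgBr, THF, 0 °C; inverse quench into cold aq. NH4Cl
Reagents that add atoms: vinylmagnesium bromide, C=C[Mg]Br
Why: Weinreb ketone synthesis should stop at the vinyl ketone because the chelated tetrahedral adduct survives until the quench, and the inverse quench keeps the released amine from adding to the enone.

Step 15
Reactants: 22 (4S)-4-[5-bromo-3-(4-bromophenoxy)-2-{[tert-butyl(dimethyl)silyl]oxy}phenoxy]-4-[(1S,5R)-2-methyl-5-{2-[(triethylsilyl)oxy]propan-2-yl}cyclohex-2-en-1-yl]pent-1-en-3-one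
Product: 23 (1S,4aS,7R,8aS)-1-[5-bromo-3-(4-bromophenoxy)-2-{[tert-butyl(dimethyl)silyl]oxy}phenoxy]-1,4a-dimethyl-7-{2-[(triethylsilyl)oxy]propan-2-yl}octahydronaphthalen-2(1H)-one (cis-fused; C3 ketone in the locants used here)
Conditions: Fe(acac)3 (30 mol %), PhSiH3, EtOH–(CH2OH)2, 60 °C
Reagents that add atoms: none
Why: In this hydrogen-atom-transfer reductive olefin coupling an iron hydride gives the tertiary C10 radical from the trisubstituted ring alkene, which should add 6-endo to the terminal carbon of the vinyl ketone (Giese addition) before the α-keto radical is reduced and protonated; the ring should close cis, setting C10, because the equatorial C7 substituent holds the C5–C4 bond axial on ring B so that C1 can only reach the same face of C10.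

Step 16
Reactants: 23 (1S,4aS,7R,8aS)-1-[5-bromo-3-(4-bromophenoxy)-2-{[tert-butyl(dimethyl)silyl]oxy}phenoxy]-1,4a-dimethyl-7-{2-[(triethylsilyl)oxy]propan-2-yl}octahydronaphthalen-2(1H)-one
Product: 24 (1S,4aS,7R,8aS)-1-[5-bromo-3-(4-bromophenoxy)-2-{[tert-butyl(dimethyl)silyl]oxy}phenoxy]-1,4a-dimethyl-7-{2-[(triethylsilyl)oxy]propan-2-yl}decahydronaphthalen-2-ol (C3 carbinol of either configuration)
Conditions: NaBH4, MeOH–THF, 0 °C
Reagents that add atoms: none
Why: Borohydride reduction of the ketone should give the secondary alcohol, and the configuration of the new C3 carbinol does not matter because the oxygen is removed in step 19.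

Step 17
Reactants: 24 (1S,4aS,7R,8aS)-1-[5-bromo-3-(4-bromophenoxy)-2-{[tert-butyl(dimethyl)silyl]oxy}phenoxy]-1,4a-dimethyl-7-{2-[(triethylsilyl)oxy]propan-2-yl}decahydronaphthalen-2-ol
Product: 25 (1S,4aS,7R,8aS)-1-[5-allyl-3-(4-allylphenoxy)-2-{[tert-butyl(dimethyl)silyl]oxy}phenoxy]-1,4a-dimethyl-7-{2-[(triethylsilyl)oxy]propan-2-yl}decahydronaphthalen-2-ol
Conditions: allylSnBu3, Pd(PPh3)4 (10 mol %), toluene, 110 °C
Reagents that add atoms: allyltributylstannane, C=CC[Sn](CCCC)(CCCC)CCCC
Why: Twofold Stille coupling of the two aryl bromides with the allylstannane under neutral, fluoride-free conditions should leave both silyl ethers and the free alcohol intact, and it is placed before the radical deoxygenation because aryl bromides would not survive a tin hydride.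

Step 18
Reactants: 25 (1S,4aS,7R,8aS)-1-[5-allyl-3-(4-allylphenoxy)-2-{[tert-butyl(dimethyl)silyl]oxy}phenoxy]-1,4a-dimethyl-7-{2-[(triethylsilyl)oxy]propan-2-yl}decahydronaphthalen-2-ol
Product: 26 O-{(1S,4aS,7R,8aS)-1-[5-allyl-3-(4-allylphenoxy)-2-{[tert-butyl(dimethyl)silyl]oxy}phenoxy]-1,4a-dimethyl-7-{2-[(triethylsilyl)oxy]propan-2-yl}decahydronaphthalen-2-yl} 1H-imidazole-1-carbothioate
Conditions: 1,1'-thiocarbonyldiimidazole, DMAP, toluene, 90 °C
Reagents that add atoms: 1,1'-thiocarbonyldiimidazole, S=C(n1ccnc1)n1ccnc1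
Why: Thioacylation under neutral conditions (first stage of the Barton–McCombie deoxygenation) should reach the hindered secondary alcohol without forming an alkoxide that could take over the phenolic silyl group.

Step 19
Reactants: 26 O-{(1S,4aS,7R,8aS)-1-[5-allyl-3-(4-allylphenoxy)-2-{[tert-butyl(dimethyl)silyl]oxy}phenoxy]-1,4a-dimethyl-7-{2-[(triethylsilyl)oxy]propan-2-yl}decahydronaphthalen-2-yl} 1H-imidazole-1-carbothioate
Product: 27 tert-butyl{2-(4-allylphenoxy)-4-allyl-6-[((4R,5S,7R,10R)-11-[(triethylsilyl)oxy]-5-epi-eudesman-4-yl)oxy]phenoxy}dimethylsilane (the bis-silyl ether of the target)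
Conditions: Bu3SnH (0.5 M), AIBN, toluene, 90 °C
Reagents that add atoms: none
Why: In the Barton–McCombie deoxygenation the stannyl radical adds to sulfur, the C3–O bond fragments and the secondary C3 radical is quenched by the concentrated tin hydride, which should outrun loss of the β-aryloxy group; aryl ethers, silyl ethers and terminal alkenes are inert.

Step 20
Reactants: 27 tert-butyl{2-(4-allylphenoxy)-4-allyl-6-[((4R,5S,7R,10R)-11-[(triethylsilyl)oxy]-5-epi-eudesman-4-yl)oxy]phenoxy}dimethylsilane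
Product: 28 CNP0254037.2: 4-allyl-2-(4-allylphenoxy)-6-{[(4R,5S,7R,10R)-11-hydroxy-5-epi-eudesman-4-yl]oxy}phenol
Conditions: Bu4NF, THF, 0 → 45 °C
Reagents that add atoms: none
Why: Fluoride-mediated desilylation should remove the aryl silyl ether quickly and the tertiary triethylsilyl ether on warming, and fluoride is preferred to acid because the tertiary alkyl aryl ether at C4 would ionise in acid.

**Compound list**

1 | (S)-(+)-carvone | CC1=CC[C@@H](CC1=O)C(C)=C | starting material
2 | (5S)-5-(2-hydroxypropan-2-yl)-2-methylcyclohex-2-en-1-one | CC1=CC[C@@H](CC1=O)C(C)(C)O | intermediate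
3 | (5S)-2-methyl-5-{2-[(triethylsilyl)oxy]propan-2-yl}cyclohex-2-en-1-one | CC1=CC[C@@H](CC1=O)C(C)(C)O[Si](CC)(CC)CC | intermediate
4 | (1S,5S)-2-methyl-5-{2-[(triethylsilyl)oxy]propan-2-yl}cyclohex-2-en-1-ol (cis) | CC1=CC[C@@H](C[C@@H]1O)C(C)(C)O[Si](CC)(CC)CC | intermediate
5 | propanoic acid | CCC(=O)O | starting material
6 | (1R,5S)-2-methyl-5-{2-[(triethylsilyl)oxy]propan-2-yl}cyclohex-2-en-1-yl propanoate (trans) | CC1=CC[C@@H](C[C@H]1OC(=O)CC)C(C)(C)O[Si](CC)(CC)CC | intermediate
7 | O-trimethylsilyl ketene acetal of 6 (enol ether geometry not controlled and without consequence) | CC1=CC[C@@H](C[C@H]1OC(=CC)O[Si](C)(C)C)C(C)(C)O[Si](CC)(CC)CC | intermediate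
8 | trimethylsilyl 2-[(1R,5R)-2-methyl-5-{2-[(triethylsilyl)oxy]propan-2-yl}cyclohex-2-en-1-yl]propanoate (C4 epimers) | C[Si](C)(C)OC(=O)C(C)[C@H]1C[C@H](C(C)(C)O[Si](CC)(CC)CC)CC=C1C | intermediate
9 | 2-[(1R,5R)-2-methyl-5-{2-[(triethylsilyl)oxy]propan-2-yl}cyclohex-2-en-1-yl]propanoic acid (C4 epimers) | CC(C(=O)O)[C@H]1C[C@H](C(C)(C)O[Si](CC)(CC)CC)CC=C1C | intermediate
10 | 2-[(1R,5R)-2-methyl-5-{2-[(triethylsilyl)oxy]propan-2-yl}cyclohex-2-en-1-yl]propanoyl chloride (C4 epimers) | CC(C(=O)Cl)[C@H]1C[C@H](C(C)(C)O[Si](CC)(CC)CC)CC=C1C | intermediate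
11 | 4-bromo-2,6-difluorobenzaldehyde | O=Cc1c(F)cc(Br)cc1F | starting material
12 | 4-bromophenol | Oc1ccc(Br)cc1 | starting material
13 | 4-bromo-2-(4-bromophenoxy)-6-fluorobenzaldehyde | O=Cc1c(F)cc(Br)cc1Oc1ccc(Br)cc1 | intermediate
14 | 4-bromo-2-(4-bromophenoxy)-6-hydroxybenzaldehyde | O=Cc1c(O)cc(Br)cc1Oc1ccc(Br)cc1 | intermediate
15 | 4-bromo-2-(4-bromophenoxy)-6-hydroxyphenyl formate | O=COc1c(O)cc(Br)cc1Oc1ccc(Br)cc1 | intermediate
16 | 5-bromo-3-(4-bromophenoxy)benzene-1,2-diol | Oc1cc(Br)cc(Oc2ccc(Br)cc2)c1O | intermediate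
17 | 5-bromo-3-(4-bromophenoxy)cyclohexa-3,5-diene-1,2-dione | O=C1C=C(Br)C=C(Oc2ccc(Br)cc2)C1=O | intermediate
18 | methyl(alkyl)ketene: 2-[2-methyl-5-{2-[(triethylsilyl)oxy]propan-2-yl}cyclohex-2-en-1-yl]prop-1-en-1-one, ring stereocentres as in 10 | CC(=C=O)[C@H]1C[C@H](C(C)(C)O[Si](CC)(CC)CC)CC=C1C | intermediate
19 | (3S)-6-bromo-8-(4-bromophenoxy)-3-methyl-3-[(1S,5R)-2-methyl-5-{2-[(triethylsilyl)oxy]propan-2-yl}cyclohex-2-en-1-yl]-2,3-dihydro-1,4-benzodioxin-2-one | Brc1ccc(Oc2cc(Br)cc3O[C@@](C)([C@H]4C[C@H](C(C)(C)O[Si](CC)(CC)CC)CC=C4C)C(=O)Oc23)cc1 | intermediate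
20 | (2S)-2-[5-bromo-3-(4-bromophenoxy)-2-hydroxyphenoxy]-N-methoxy-N-methyl-2-[(1S,5R)-2-methyl-5-{2-[(triethylsilyl)oxy]propan-2-yl}cyclohex-2-en-1-yl]propanamide | Brc1ccc(Oc2cc(Br)cc(O[C@@](C)([C@H]3C[C@H](C(C)(C)O[Si](CC)(CC)CC)CC=C3C)C(=O)N(C)OC)c2O)cc1 | intermediate
21 | O2'-tert-butyldimethylsilyl ether of 20 | Brc1ccc(Oc2cc(Br)cc(O[C@@](C)([C@H]3C[C@H](C(C)(C)O[Si](CC)(CC)CC)CC=C3C)C(=O)N(C)OC)c2O[Si](C)(C)C(C)(C)C)cc1 | intermediate
22 | (4S)-4-[5-bromo-3-(4-bromophenoxy)-2-{[tert-butyl(dimethyl)silyl]oxy}phenoxy]-4-[(1S,5R)-2-methyl-5-{2-[(triethylsilyl)oxy]propan-2-yl}cyclohex-2-en-1-yl]pent-1-en-3-one | Brc1ccc(Oc2cc(Br)cc(O[C@@](C)([C@H]3C[C@H](C(C)(C)O[Si](CC)(CC)CC)CC=C3C)C(=O)C=C)c2O[Si](C)(C)C(C)(C)C)cc1 | intermediate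
23 | (1S,4aS,7R,8aS)-1-[5-bromo-3-(4-bromophenoxy)-2-{[tert-butyl(dimethyl)silyl]oxy}phenoxy]-1,4a-dimethyl-7-{2-[(triethylsilyl)oxy]propan-2-yl}octahydronaphthalen-2(1H)-one (cis-fused) | Brc1ccc(Oc2cc(Br)cc(O[C@]3(C)C(=O)CC[C@]4(C)CC[C@@H](C(C)(C)O[Si](CC)(CC)CC)C[C@@H]43)c2O[Si](C)(C)C(C)(C)C)cc1 | intermediate
24 | C3 alcohol of 23 (decahydronaphthalen-2-ol, carbinol configuration not defined) | Brc1ccc(Oc2cc(Br)cc(O[C@]3(C)C(O)CC[C@]4(C)CC[C@@H](C(C)(C)O[Si](CC)(CC)CC)C[C@@H]43)c2O[Si](C)(C)C(C)(C)C)cc1 | intermediate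
25 | diallyl analogue of 24 (allyl at C5' and at the para position of the outer aryloxy ring) | C=CCc1ccc(Oc2cc(CC=C)cc(O[C@]3(C)C(O)CC[C@]4(C)CC[C@@H](C(C)(C)O[Si](CC)(CC)CC)C[C@@H]43)c2O[Si](C)(C)C(C)(C)C)cc1 | intermediate
26 | O-(C3) 1H-imidazole-1-carbothioate of 25 | C=CCc1ccc(Oc2cc(CC=C)cc(O[C@]3(C)C(OC(=S)n5ccnc5)CC[C@]4(C)CC[C@@H](C(C)(C)O[Si](CC)(CC)CC)C[C@@H]43)c2O[Si](C)(C)C(C)(C)C)cc1 | intermediate
27 | bis-silyl ether of the target (O2' tert-butyldimethylsilyl, O11 triethylsilyl; C3 methylene) | C=CCc1ccc(Oc2cc(CC=C)cc(O[C@]3(C)CCC[C@]4(C)CC[C@@H](C(C)(C)O[Si](CC)(CC)CC)C[C@@H]43)c2O[Si](C)(C)C(C)(C)C)cc1 | intermediate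
28 | CNP0254037.2: 4-allyl-2-(4-allylphenoxy)-6-{[(4R,5S,7R,10R)-11-hydroxy-5-epi-eudesman-4-yl]oxy}phenol | C=CCc1ccc(Oc2cc(CC=C)cc(O[C@]3(C)CCC[C@]4(C)CC[C@@H](C(C)(C)O)C[C@@H]43)c2O)cc1 | target

**Step count and risks**

Total steps: 20. Longest linear sequence: 16 steps (steps 1–6, then 11–20); the quinone branch (steps 7–10) joins at step 11.

Most likely to fail:

Step 11. The hindered, fully substituted enolate may form or react too slowly with a quinone that is far less electrophilic than a tetrahalo-o-quinone. It may also bond to O2' instead of O3', or its two faces may be poorly differentiated. The fallback makes the C4–O3' bond by known chemistry with C4 as the oxygen-bearing partner; it sets out from acid 9 and returns at 19.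
- The dianion of 9 (LiN(iPr)2, THF) is oxygenated with O2 and the hydroperoxide reduced with P(OEt)3 to the (2S)-2-hydroxy acid F1; the C4 epimers are separated here.
- Its dipotassium salt (KN(SiMe3)2, DMF) displaces one fluorine of aldehyde 11 to give the fluoro aryl ether acid F2.
- KOH in DMSO–H2O replaces the second fluorine to give the salicylaldehyde acid F3.
- Dakin oxidation (H2O2, NaOH; no peracid, so the ring B alkene is spared) gives the catechol acid F4.
- Carbodiimide lactonisation, possible only through O2' in a six-membered ring, gives the 8-hydroxybenzodioxinone F5.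
- Chan–Lam coupling of the remaining O1'H with (4-bromophenyl)boronic acid (Cu(OAc)2, pyridine, air, CH2Cl2) gives 19.

Step 15. Hydrogen-atom transfer may go to the vinyl ketone, so the acceptor is reduced before the ring closes, or the tertiary radical may be quenched before it cyclises. The fallback generates the same C10 radical without a metal hydride in the presence of the enone; it sets out from amide 21 and returns at 23.
- Mukaiyama hydration of the ring alkene of 21 (Co(acac)2, PhSiH3, O2) gives the C10 tertiary alcohol F6.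
- Excess vinylmagnesium bromide gives the hydroxy vinyl ketone F7.
- Acylation with methyl chlorooxoacetate (Et3N, DMAP) gives the methyl oxalate F8, and one equivalent of aqueous CsOH gives the caesium oxalate F9.
- Visible-light photoredox decarboxylation ([Ir(dF(CF3)ppy)2(dtbbpy)]PF6, blue light, DME–DMF, H2O) releases the tertiary radical, which closes onto C1 to give 23.

Step 19. The C3 radical may expel the neighbouring C4 aryloxy group (β-scission to a C3=C4 alkene) instead of abstracting hydrogen, and thioacylation of the hindered alcohol in step 18 may stall. The fallback removes the oxygen without a radical at C3; it sets out from ketone 23 and returns at 27.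
- Ketone 23 is converted (KN(SiMe3)2, PhNTf2, THF, −78 °C; C2 is the only enolisable position) into the enol triflate F10.
- Palladium-catalysed formate reduction (Pd(OAc)2, PPh3, Bu3N, HCO2H, DMF, 40 °C) gives the C2=C3 alkene F11; zerovalent palladium should insert into an alkenyl triflate well below the temperature needed for an aryl bromide.
- Hydrogenation over RhCl(PPh3)3, which leaves aryl bromides alone, gives the saturated dibromide F12.
- The twofold Stille allylation of step 17 applied to F12 gives 27.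

Further compounds
F1 | step 11 | (2S)-2-hydroxy-2-[(1S,5R)-2-methyl-5-{2-[(triethylsilyl)oxy]propan-2-yl}cyclohex-2-en-1-yl]propanoic acid | O[C@@](C)([C@H]1C[C@H](C(C)(C)O[Si](CC)(CC)CC)CC=C1C)C(O)=O
F2 | step 11 | (2S)-2-(5-bromo-3-fluoro-2-formylphenoxy)-2-[(1S,5R)-2-methyl-5-{2-[(triethylsilyl)oxy]propan-2-yl}cyclohex-2-en-1-yl]propanoic acid | O=Cc1c(F)cc(Br)cc1O[C@@](C)([C@H]1C[C@H](C(C)(C)O[Si](CC)(CC)CC)CC=C1C)C(O)=O
F3 | step 11 | (2S)-2-(5-bromo-2-formyl-3-hydroxyphenoxy)-2-[(1S,5R)-2-methyl-5-{2-[(triethylsilyl)oxy]propan-2-yl}cyclohex-2-en-1-yl]propanoic acid | O=Cc1c(O)cc(Br)cc1O[C@@](C)([C@H]1C[C@H](C(C)(C)O[Si](CC)(CC)CC)CC=C1C)C(O)=O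
F4 | step 11 | (2S)-2-(5-bromo-2,3-dihydroxyphenoxy)-2-[(1S,5R)-2-methyl-5-{2-[(triethylsilyl)oxy]propan-2-yl}cyclohex-2-en-1-yl]propanoic acid | Oc1cc(Br)cc(O[C@@](C)([C@H]2C[C@H](C(C)(C)O[Si](CC)(CC)CC)CC=C2C)C(O)=O)c1O
F5 | step 11 | (3S)-6-bromo-8-hydroxy-3-methyl-3-[(1S,5R)-2-methyl-5-{2-[(triethylsilyl)oxy]propan-2-yl}cyclohex-2-en-1-yl]-2,3-dihydro-1,4-benzodioxin-2-one | Oc1cc(Br)cc2O[C@@](C)([C@H]3C[C@H](C(C)(C)O[Si](CC)(CC)CC)CC=C3C)C(=O)Oc12
F6 | step 15 | C10 tertiary alcohol from hydration of 21 (2-hydroxy-2-methylcyclohexyl in place of the cyclohexenyl ring; C10 epimers) | Brc1ccc(Oc2cc(Br)cc(O[C@@](C)([C@H]3C[C@H](C(C)(C)O[Si](CC)(CC)CC)CCC3(C)O)C(=O)N(C)OC)c2O[Si](C)(C)C(C)(C)C)cc1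
F7 | step 15 | vinyl ketone from F6 (pent-1-en-3-one carrying the C10 tertiary alcohol) | Brc1ccc(Oc2cc(Br)cc(O[C@@](C)([C@H]3C[C@H](C(C)(C)O[Si](CC)(CC)CC)CCC3(C)O)C(=O)C=C)c2O[Si](C)(C)C(C)(C)C)cc1
F8 | step 15 | methyl oxalate of the C10 alcohol of F7 | Brc1ccc(Oc2cc(Br)cc(O[C@@](C)([C@H]3C[C@H](C(C)(C)O[Si](CC)(CC)CC)CCC3(C)OC(=O)C(=O)OC)C(=O)C=C)c2O[Si](C)(C)C(C)(C)C)cc1
F9 | step 15 | caesium oxalate from F8 | Brc1ccc(Oc2cc(Br)cc(O[C@@](C)([C@H]3C[C@H](C(C)(C)O[Si](CC)(CC)CC)CCC3(C)OC(=O)C([O-])=O)C(=O)C=C)c2O[Si](C)(C)C(C)(C)C)cc1.[Cs+]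
F10 | step 19 | C3 enol trifluoromethanesulfonate of 23 (C2=C3 double bond) | Brc1ccc(Oc2cc(Br)cc(O[C@]3(C)C(OS(=O)(=O)C(F)(F)F)=CC[C@]4(C)CC[C@@H](C(C)(C)O[Si](CC)(CC)CC)C[C@@H]43)c2O[Si](C)(C)C(C)(C)C)cc1
F11 | step 19 | C2=C3 alkene from reduction of F10 | Brc1ccc(Oc2cc(Br)cc(O[C@]3(C)C=CC[C@]4(C)CC[C@@H](C(C)(C)O[Si](CC)(CC)CC)C[C@@H]43)c2O[Si](C)(C)C(C)(C)C)cc1
F12 | step 19 | dibromo analogue of 27 (C3 methylene, both aryl bromides in place) | Brc1ccc(Oc2cc(Br)cc(O[C@]3(C)CCC[C@]4(C)CC[C@@H](C(C)(C)O[Si](CC)(CC)CC)C[C@@H]43)c2O[Si](C)(C)C(C)(C)C)cc1
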